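## Retrosynthetic overview

- Late moves: acid 20 comes from ester 19. Ester 19 comes from a para-Claisen shift of a prenyl group from O5 to C8, the only aromatic C–H, which lies para to O5. Its precursor 16 comes from dihydropyranocoumarin 13, whose O5–C(=O) lactone is a temporary ring masking both C5–OH and the acid.
- The (R)-benzylic centre comes from a copper hydride conjugate reduction of 4-propylcoumarin 12. All six side-chain carbons arrive in a Pechmann condensation on phloroglucinol.
- Key disconnection: C3–C4 of the dihydropyran ring (chroman numbering). Enabling feature: C3 bears only H and CH3 next to the O-bearing stereocentre C2, so it is the hydrogen-atom adduct of a vinyl group on C2. C4 is a bare CH2 on aromatic C4a, ortho to C8a–O1, so it is an aryl aldehyde at the sulfonylhydrazone level that ends as CH2 after loss of N2. The O1 tether places the two carbons in 6-exo distance.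
- C2 comes from (R)-but-3-en-2-ol by Mitsunobu inversion. The C4 carbon comes from a C8-selective Vilsmeier–Haack formylation of the coumarin.
- Ring order: benzene ring bought, pyranone ring formed (step 1), dihydropyran ring formed (step 6), pyranone ring opened (step 8).

Key step: step 6

Numbering: bicyclic coumarins use chromen-2-one numbering. Tricycles use pyrano[2,3-f]chromen-2-one numbering, in which C8, C9, C10 and C6 correspond to C2, C3, C4 and C8 of the target. Ring-opened compounds use chroman numbering.

Assumption: the sense of induction of the copper hydride/(S)-DTBM-SEGPHOS catalyst on 12 is assigned by analogy with other 4-substituted coumarins; if it delivers the (4S) epimer, the equally available (R)-ligand is used.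

## Route

Step 1
Reactants: 1 phloroglucinol; 2 ethyl 3-oxohexanoate
Product: 3 5,7-dihydroxy-4-propyl-2H-chromen-2-one
Conditions: conc. H2SO4, 0 °C to rt; ice water
Reagents that add atoms: none
Why: Pechmann condensation, in which acid-promoted transesterification and ring closure with dehydration on the symmetric, highly nucleophilic phloroglucinol can give only one regioisomer and brings in all six carbons of the later hexanoic acid chain, with no stereocentre formed.

Step 2
Reactants: 3 5,7-dihydroxy-4-propyl-2H-chromen-2-one
Product: 4 5,7-dihydroxy-2-oxo-4-propyl-2H-chromene-8-carbaldehyde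
Conditions: N-methylformanilide, POCl3, ClCH2CH2Cl, 75 °C; then H2O, aq. NaOAc
Reagents that add atoms: N-methylformanilide CN(C=O)c1ccccc1; water O
Why: Vilsmeier–Haack formylation, in which 5,7-dihydroxy-4-alkylcoumarins take acyl-type electrophiles preferentially at C8 (ortho to 7-OH, para to 5-OH, away from the crowded 4-propyl/5-OH region) and the product is stabilised by the 7-OH to formyl chelate; this carbon becomes C4 of the target.

Step 3
Reactants: 4 5,7-dihydroxy-2-oxo-4-propyl-2H-chromene-8-carbaldehyde
Product: 5 7-hydroxy-5-methoxy-2-oxo-4-propyl-2H-chromene-8-carbaldehyde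
Conditions: MeI (1.05 equiv), K2CO3 (1.1 equiv), acetone, rt
Reagents that add atoms: iodomethane CI
Why: Williamson methylation with one equivalent of base, selective because the 5-OH (para to the formyl group, not hydrogen-bonded) is the more acidic and exposed phenol while the 7-OH is held in the chelate with the 8-formyl group.

Step 4
Reactants: 5 7-hydroxy-5-methoxy-2-oxo-4-propyl-2H-chromene-8-carbaldehyde; 6 (R)-but-3-en-2-ol
Product: 7 7-[(2S)-but-3-en-2-yloxy]-5-methoxy-2-oxo-4-propyl-2H-chromene-8-carbaldehyde
Conditions: PPh3, DIAD, THF, 0 °C to rt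
Reagents that add atoms: none
Why: Mitsunobu etherification, in which the acidic phenol displaces the activated secondary alcohol by SN2 with inversion, so (R)-6 gives the (S)-ether that is C2 of the target, and low temperature in a non-ionising solvent holds back the SN2' and ionisation paths of the allylic system.

Step 5
Reactants: 7 7-[(2S)-but-3-en-2-yloxy]-5-methoxy-2-oxo-4-propyl-2H-chromene-8-carbaldehyde; 8 2,4,6-trimethylbenzenesulfonohydrazide
Product: 9 (E)-N'-({7-[(2S)-but-3-en-2-yloxy]-5-methoxy-2-oxo-4-propyl-2H-chromen-8-yl}methylidene)-2,4,6-trimethylbenzenesulfonohydrazide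
Conditions: 8 (1.0 equiv), MeOH/THF, rt; filtration
Reagents that add atoms: none
Why: Condensation of an aldehyde with a sulfonylhydrazide to the (E)-sulfonylhydrazone, which should crystallise so that no free hydrazide (a diimide source that would reduce the vinyl group) is carried into step 6.

Step 6
Reactants: 9 (E)-N'-({7-[(2S)-but-3-en-2-yloxy]-5-methoxy-2-oxo-4-propyl-2H-chromen-8-yl}methylidene)-2,4,6-trimethylbenzenesulfonohydrazide
Product: 12 (8S,9R)-5-methoxy-8,9-dimethyl-4-propyl-9,10-dihydro-2H,8H-pyrano[2,3-f]chromen-2-one, via cyclised sulfonylhydrazide 10 (not isolated), via benzylic diazene 11 (not isolated)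
Conditions: Fe(acac)3 (30 mol %), PhSiH3 (3 equiv), degassed THF/MeOH 1:1, 0.02 M, argon, 40 °C; then 65 °C
Reagents that add atoms: none
Why: Proposed new method: a trivalent iron hydride made from Fe(acac)3 and PhSiH3 transfers a hydrogen atom to the terminal CH2 of the vinyl group (Markovnikov metal-hydride hydrogen atom transfer), creating the C9 methyl group and a nucleophilic secondary radical at C9 that adds to the hydrazone carbon; the N-centred radical is reduced by divalent iron and protonated by MeOH to 10, and warming expels mesitylenesulfinic acid and then N2 from diazene 11, leaving only CH2 at C10. The closest known reaction types are the iron-hydride hydromethylation of olefins with formaldehyde sulfonylhydrazones, hydrogen-atom-transfer cyclisations of alkene-tethered hydrazones, radical Wolff–Kishner-type alkylations of aryl aldehyde sulfonylhydrazones and the Caglioti-type decay of N-alkyl-N'-sulfonylhydrazides; what is new is their union in a traceless ring closure. The dihydropyran ring closes in the 6-exo-trig mode on the C=N bond. The C9 stereocentre is controlled by the C8 stereocentre, because in the chair-like transition state the C8 methyl lies pseudo-equatorial and the methyl on the planar radical should also turn pseudo-equatorial, away from the hydrazone nitrogen substituent, favouring the 8,9-trans (8S,9R) isomer, while the transient C10 centre is erased with N2. The step needs chemoselectivity between the vinyl group and the coumarin C3=C4 bond, which is secured because the latter is an electron-poor, β,β-disubstituted, peri-hindered olefin of the kind that survives these conditions and lies out of reach of the radical, and because the prenyl group is deliberately absent until step 9. High dilution and exclusion of oxygen favour cyclisation over premature reduction or oxygenation of the radical.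

Step 7
Reactants: 12 (8S,9R)-5-methoxy-8,9-dimethyl-4-propyl-9,10-dihydro-2H,8H-pyrano[2,3-f]chromen-2-one
Product: 13 (4R,8S,9R)-5-methoxy-8,9-dimethyl-4-propyl-3,4,9,10-tetrahydro-2H,8H-pyrano[2,3-f]chromen-2-one
Conditions: Cu(OAc)2·H2O (5 mol %), (S)-DTBM-SEGPHOS (5.5 mol %), (EtO)2MeSiH (1.5 equiv), t-BuOH (1.5 equiv), toluene, −10 °C to rt
Reagents that add atoms: none
Why: Asymmetric conjugate reduction with a ligated monovalent copper hydride, established for 4-substituted coumarins and β-aryl-β-alkyl enoates, in which the chiral bisphosphine decides the face of C4 that receives hydride (catalyst control), t-BuOH protonates the copper enolate, and limited silane at low temperature guards against further reduction to the lactol.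

Step 8
Reactants: 13 (4R,8S,9R)-5-methoxy-8,9-dimethyl-4-propyl-3,4,9,10-tetrahydro-2H,8H-pyrano[2,3-f]chromen-2-one; 14 1-bromo-3-methylbut-2-ene (prenyl bromide)
Product: 16 methyl (3R)-3-[(2S,3R)-7-methoxy-2,3-dimethyl-5-(3-methylbut-2-enyloxy)chroman-6-yl]hexanoate, via sodium phenolate 15 (not isolated)
Conditions: NaOMe (1.05 equiv), MeOH/THF, 0 °C; evaporation; 14 (1.3 equiv), DMF, 0 °C to rt
Reagents that add atoms: sodium methoxide C[O-].[Na+]
Why: Methanolysis of the aryl ester, driven by release of the weakly basic phenoxide, followed by Williamson O-alkylation of that phenoxide in the same flask, which avoids isolating a hydroxy ester prone to relactonise and touches no stereocentre.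

Step 9
Reactants: 16 methyl (3R)-3-[(2S,3R)-7-methoxy-2,3-dimethyl-5-(3-methylbut-2-enyloxy)chroman-6-yl]hexanoate
Product: 19 methyl (3R)-3-[(2S,3R)-5-hydroxy-7-methoxy-2,3-dimethyl-8-(3-methylbut-2-enyl)chroman-6-yl]hexanoate, via ortho-dienone 17 (not isolated), via para-dienone 18 (not isolated)
Conditions: PhNEt2, 200 °C, sealed tube, argon
Reagents that add atoms: none
Why: Para-Claisen (Claisen–Cope) rearrangement, in which both ortho positions (C4a, C6) are blocked, so the [3,3] shift to the less hindered C4a gives dienone 17 that cannot enolise and passes by a Cope [3,3] shift to C8, the double allyl inversion returning the linear prenyl group and tautomerisation of 18 regenerating the C5 phenol.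

Step 10
Reactants: 19 methyl (3R)-3-[(2S,3R)-5-hydroxy-7-methoxy-2,3-dimethyl-8-(3-methylbut-2-enyl)chroman-6-yl]hexanoate
Product: 20 (3R)-3-[(2S,3R)-5-hydroxy-7-methoxy-2,3-dimethyl-8-(3-methylbut-2-enyl)chroman-6-yl]hexanoic acid (target)
Conditions: LiOH (3 equiv), THF/MeOH/H2O, rt; then 1 M HCl to pH 4–5, 0 °C, rapid extraction
Reagents that add atoms: lithium hydroxide [Li+].[OH-]
Why: Saponification of a methyl ester without an α-stereocentre, with cold and only mildly acidic work-up so that the free hydroxy acid is not driven back to the lactone and the prenyl group is not protonated.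

## Compound list

1 | phloroglucinol | Oc1cc(O)cc(O)c1 | starting material
2 | ethyl 3-oxohexanoate | CCCC(=O)CC(=O)OCC | starting material
3 | 5,7-dihydroxy-4-propyl-2H-chromen-2-one | CCCC1=CC(=O)Oc2cc(O)cc(O)c12 | intermediate
4 | 5,7-dihydroxy-2-oxo-4-propyl-2H-chromene-8-carbaldehyde | CCCC1=CC(=O)Oc2c(C=O)c(O)cc(O)c12 | intermediate
5 | 7-hydroxy-5-methoxy-2-oxo-4-propyl-2H-chromene-8-carbaldehyde | CCCC1=CC(=O)Oc2c(C=O)c(O)cc(OC)c12 | intermediate
6 | (R)-but-3-en-2-ol | C[C@@H](O)C=C | starting material
7 | 7-[(2S)-but-3-en-2-yloxy]-5-methoxy-2-oxo-4-propyl-2H-chromene-8-carbaldehyde | CCCC1=CC(=O)Oc2c(C=O)c(O[C@@H](C)C=C)cc(OC)c12 | intermediate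
8 | 2,4,6-trimethylbenzenesulfonohydrazide | Cc1cc(C)c(S(=O)(=O)NN)c(C)c1 | starting material
9 | (E)-mesitylenesulfonylhydrazone of 7 | CCCC1=CC(=O)Oc2c(/C=N/NS(=O)(=O)c3c(C)cc(C)cc3C)c(O[C@@H](C)C=C)cc(OC)c12 | intermediate
10 | N'-[(8S,9R)-5-methoxy-8,9-dimethyl-2-oxo-4-propyl-9,10-dihydro-2H,8H-pyrano[2,3-f]chromen-10-yl]-2,4,6-trimethylbenzenesulfonohydrazide (C10 not defined, not isolated) | CCCC1=CC(=O)Oc2c3c(cc(OC)c12)O[C@@H](C)[C@H](C)C3NNS(=O)(=O)c1c(C)cc(C)cc1C | intermediate
11 | (8S,9R)-10-diazenyl-5-methoxy-8,9-dimethyl-4-propyl-9,10-dihydro-2H,8H-pyrano[2,3-f]chromen-2-one (not isolated) | CCCC1=CC(=O)Oc2c3c(cc(OC)c12)O[C@@H](C)[C@H](C)C3N=N | intermediate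
12 | (8S,9R)-5-methoxy-8,9-dimethyl-4-propyl-9,10-dihydro-2H,8H-pyrano[2,3-f]chromen-2-one | CCCC1=CC(=O)Oc2c3c(cc(OC)c12)O[C@@H](C)[C@H](C)C3 | intermediate
13 | (4R,8S,9R)-5-methoxy-8,9-dimethyl-4-propyl-3,4,9,10-tetrahydro-2H,8H-pyrano[2,3-f]chromen-2-one | CCC[C@@H]1CC(=O)Oc2c3c(cc(OC)c12)O[C@@H](C)[C@H](C)C3 | intermediate
14 | 1-bromo-3-methylbut-2-ene | CC(C)=CCBr | starting material
15 | sodium phenolate of methyl (3R)-3-[(2S,3R)-5-hydroxy-7-methoxy-2,3-dimethylchroman-6-yl]hexanoate (not isolated) | CCC[C@H](CC(=O)OC)c1c([O-])c2c(cc1OC)O[C@@H](C)[C@H](C)C2.[Na+] | intermediate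
16 | methyl (3R)-3-[(2S,3R)-7-methoxy-2,3-dimethyl-5-(3-methylbut-2-enyloxy)chroman-6-yl]hexanoate | CCC[C@H](CC(=O)OC)c1c(OCC=C(C)C)c2c(cc1OC)O[C@@H](C)[C@H](C)C2 | intermediate
17 | ortho-dienone with a 2-methylbut-3-en-2-yl group on C4a (C4a not defined, not isolated) | CCC[C@H](CC(=O)OC)C1=C(OC)C=C2O[C@@H](C)[C@H](C)CC2(C(C)(C)C=C)C1=O | intermediate
18 | para-dienone with H and prenyl on C8 (C8 not defined, not isolated) | CCC[C@H](CC(=O)OC)C1=C(OC)C(CC=C(C)C)C2=C(C1=O)C[C@@H](C)[C@H](C)O2 | intermediate
19 | methyl (3R)-3-[(2S,3R)-5-hydroxy-7-methoxy-2,3-dimethyl-8-(3-methylbut-2-enyl)chroman-6-yl]hexanoate | CCC[C@H](CC(=O)OC)c1c(O)c2c(c(CC=C(C)C)c1OC)O[C@@H](C)[C@H](C)C2 | intermediate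
20 | (3R)-3-[(2S,3R)-5-hydroxy-7-methoxy-2,3-dimethyl-8-(3-methylbut-2-enyl)chroman-6-yl]hexanoic acid | CCC[C@H](CC(=O)O)c1c(O)c2c(c(CC=C(C)C)c1OC)O[C@@H](C)[C@H](C)C2 | target

## Step count and risks

Total step count: 10. Longest linear sequence: 10 steps, from phloroglucinol 1.

**Step 6 (the labelled step).**
- The planar C9 radical may show poor facial selectivity.
- Hydrogen may be transferred back from C8–H, which transposes the olefin and loses the C8 stereochemical information.
- The aryloxy group may be lost by β-fragmentation.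
- The radical may be reduced before it cyclises.
- Hydrogen atom transfer to the coumarin double bond may compete.

The fallback uses known chemistry, sets out from 5 and comes back at 12. Asymmetric crotylboration of 5 uses excess (E)-crotyldiisopinocampheylborane, prepared from (−)-B-methoxydiisopinocampheylborane (THF/Et2O, −78 °C, ethanolamine work-up). It should form the same carbon–carbon bond intermolecularly and, under reagent control, give 7-hydroxy-8-[(1S,2S)-1-hydroxy-2-methylbut-3-enyl]-5-methoxy-4-propyl-2H-chromen-2-one F1. Intramolecular oxymercuration of the 7-OH onto the vinyl group (Hg(OAc)2, THF; then NaBH4, aq. NaOH) should close the ring through a chair with equatorial methyl groups. This gives (8S,9R,10S)-10-hydroxy-5-methoxy-8,9-dimethyl-4-propyl-9,10-dihydro-2H,8H-pyrano[2,3-f]chromen-2-one F2. Ionic deoxygenation of the electron-rich benzylic alcohol (Et3SiH, CF3CO2H, CH2Cl2, 0 °C) then gives 12.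

**Step 7.**
- Hydride delivery to C4 may be slow because of the peri methoxy group.
- Facial selectivity may be low.
- The lactone carbonyl may be over-reduced.

The fallback replaces catalyst control by separation of diastereomers, sets out from 12 and comes back at 13. Unselective hydrogenation (H2, Pd/C, EtOAc/AcOH) gives the C4-epimeric (8S,9R)-5-methoxy-8,9-dimethyl-4-propyl-3,4,9,10-tetrahydro-2H,8H-pyrano[2,3-f]chromen-2-one F3. Aminolysis of the lactone with (S)-1-phenylethylamine (toluene, 60 °C) gives two diastereomeric hydroxy amides. Chromatography or crystallisation isolates (3R)-3-[(2S,3R)-5-hydroxy-7-methoxy-2,3-dimethylchroman-6-yl]-N-[(1S)-1-phenylethyl]hexanamide F4. Acid-promoted relactonisation (TsOH·H2O, toluene, reflux) releases the amine and gives 13.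

**Step 9.**
- The first [3,3] shift may be slow because it must join two fully substituted carbons.
- The prenyl group may be lost as isoprene by ionisation or a retro-ene process.

The fallback replaces the rearrangement by halogenation and cross-coupling, sets out from 13 and comes back at 20. Bromination of the only free aromatic position (NBS, MeCN, 0 °C) gives (4R,8S,9R)-6-bromo-5-methoxy-8,9-dimethyl-4-propyl-3,4,9,10-tetrahydro-2H,8H-pyrano[2,3-f]chromen-2-one F5. Stille coupling with tributyl(3-methylbut-2-enyl)stannane (Pd(PPh3)4, DMF, 100 °C) gives (4R,8S,9R)-5-methoxy-8,9-dimethyl-6-(3-methylbut-2-enyl)-4-propyl-3,4,9,10-tetrahydro-2H,8H-pyrano[2,3-f]chromen-2-one F6. Opening of the lactone under the conditions of step 10 gives 20. Loss of methanol from 19 at 200 °C in the main route would lead to this same lactone and would therefore be harmless.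

## Further compounds

F1 | step 6 | 7-hydroxy-8-[(1S,2S)-1-hydroxy-2-methylbut-3-enyl]-5-methoxy-4-propyl-2H-chromen-2-one | C=C[C@H](C)[C@H](O)c1c(O)cc(OC)c2c1OC(=O)C=C2CCC
F2 | step 6 | (8S,9R,10S)-10-hydroxy-5-methoxy-8,9-dimethyl-4-propyl-9,10-dihydro-2H,8H-pyrano[2,3-f]chromen-2-one | CCCC1=CC(=O)Oc2c3c(cc(OC)c12)O[C@@H](C)[C@H](C)[C@@H]3O
F3 | step 7 | (8S,9R)-5-methoxy-8,9-dimethyl-4-propyl-3,4,9,10-tetrahydro-2H,8H-pyrano[2,3-f]chromen-2-one, C4 epimers | CCCC1CC(=O)Oc2c3c(cc(OC)c12)O[C@@H](C)[C@H](C)C3
F4 | step 7 | (3R)-3-[(2S,3R)-5-hydroxy-7-methoxy-2,3-dimethylchroman-6-yl]-N-[(1S)-1-phenylethyl]hexanamide | CCC[C@H](CC(=O)N[C@@H](C)c1ccccc1)c1c(O)c2c(cc1OC)O[C@@H](C)[C@H](C)C2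
F5 | step 9 | (4R,8S,9R)-6-bromo-5-methoxy-8,9-dimethyl-4-propyl-3,4,9,10-tetrahydro-2H,8H-pyrano[2,3-f]chromen-2-one | CCC[C@@H]1CC(=O)Oc2c3c(c(Br)c(OC)c12)O[C@@H](C)[C@H](C)C3
F6 | step 9 | (4R,8S,9R)-5-methoxy-8,9-dimethyl-6-(3-methylbut-2-enyl)-4-propyl-3,4,9,10-tetrahydro-2H,8H-pyrano[2,3-f]chromen-2-one | CCC[C@@H]1CC(=O)Oc2c3c(c(CC=C(C)C)c(OC)c12)O[C@@H](C)[C@H](C)C3
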